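**Retrosynthetic overview**
1. Open the ring O1–C2 bond of the dihydropyranone (retro 6-endo-trig oxa-Michael). The target becomes its achiral acyclic isomer, (5E,18Z)-heptacosa-5,18-diene-2,4-dione, so the C–O bond, the ring and the only stereocentre are made together in the last step.
2. Remove the terminal acetyl group of the enedione (C-acylation of a kinetic enolate), giving (3E,16Z)-pentacosa-3,16-dien-2-one plus an acetyl donor.
3. Cut the E-alkene (Wittig), giving (Z)-docos-13-enal plus the acetonyl ylide. The aldehyde is made in the flask from erucyl alcohol, which brings the Z-alkene.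
4. Ring order: there is one ring only (ring A, the dihydropyranone), and it is closed last.

Assumption: the sense of induction of the new step cannot be known in advance, so the route is written for whichever of the two equally available enantiomers of TRIP gives the (R)-product.

**Step 1**
Reactants: 1 (Z)-docos-13-en-1-ol (erucyl alcohol); 2 1-(triphenylphosphoranylidene)propan-2-one
Product: 4 (3E,16Z)-pentacosa-3,16-dien-2-one, via (Z)-docos-13-enal 3 (not isolated)
Conditions: TEMPO (10 mol %), PhI(OAc)2 (1.1 equiv), CH2Cl2, rt, 3 h; then 2 (1.5 equiv), 40 °C, 16 h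
Reagents that add atoms: none
Why: TEMPO/PhI(OAc)2 oxidises the primary alcohol to the aldehyde without touching the isolated Z-alkene, and the stabilised keto ylide then gives the E-enone (one-pot oxidation–Wittig olefination, usually above 95:5 E:Z, with the liberated acetic acid acting as the usual co-catalyst); no stereocentre is formed.

**Step 2**
Reactants: 4 (3E,16Z)-pentacosa-3,16-dien-2-one; 5 1-acetyl-1H-benzotriazole
Product: 8 (5E,18Z)-heptacosa-5,18-diene-2,4-dione, via lithium dienolate 6 (not isolated), via lithium diketonate 7 (not isolated)
Conditions: LiN(SiMe3)2 (2.2 equiv), THF, −78 °C, slow addition of 4, 45 min; 5 (1.3 equiv), −78 to −40 °C, 2 h; AcOH (2.5 equiv), −78 °C, then pH 7 buffer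
Reagents that add atoms: none
Why: Adding 4 to excess hindered base at −78 °C removes the α'-methyl proton kinetically, N-acylbenzotriazoles acylate lithium enolates on carbon, and the second equivalent of base holds the product as its chelated diketonate, which cannot cyclise, until the cold mild quench (crossed Claisen-type C-acylation); no stereocentre is formed and both alkenes are untouched.

**Step 3**
Reactants: 8 (5E,18Z)-heptacosa-5,18-diene-2,4-dione
Product: 10 (R)-2-[(Z)-henicos-12-en-1-yl]-6-methyl-2,3-dihydro-4H-pyran-4-one, via 2H-pyran-4-ol dienol 9 (not isolated)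
Conditions: 3,3'-bis(2,4,6-triisopropylphenyl)-1,1'-binaphthyl-2,2'-diyl hydrogen phosphate, TRIP (10 mol %) of the handedness that delivers (R)-10, cyclohexane (0.05 M), 40 °C, 24–48 h, stopped at full conversion
Reagents that add atoms: none
Why: Proposed new method: enantioselective 6-endo-trig oxa-Michael cycloisomerisation of an acyclic alkenyl 1,3-diketone through its enol oxygen — the bifunctional phosphoric acid replaces the internal hydrogen bond of the enol tautomer of 8 by two external ones (P=O to the C2 enol O–H, P–OH to the C4 carbonyl oxygen), holds the non-chelated conformer in which the enol oxygen lies over C6, and relays the proton as the O–C6 bond forms to give dienol 9, which tautomerises to 10; the 2,4,6-triisopropylphenyl walls should leave one orientation for the long alkyl chain so that oxygen adds to the Re face of C6 and sets the (R) centre, the weak acid leaves the Z-alkene alone and should avoid Nazarov closure, high dilution suppresses intermolecular C-Michael addition, and ring closure is expected to be downhill for an alkyl-substituted acceptor so that the reverse reaction (the only racemisation path) is slow; the closest known reaction types are the racemic acid-mediated cyclisation of alkenyl 1,3-diketones to dihydropyranones, the organocatalytic asymmetric 2'-hydroxychalcone-to-flavanone cyclisation and phosphoric-acid-catalysed intramolecular oxa-Michael closures of hydroxy enoyl thioesters.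

**Compound list**
1 | (Z)-docos-13-en-1-ol (erucyl alcohol) | CCCCCCCC/C=C\CCCCCCCCCCCCO | starting material
2 | 1-(triphenylphosphoranylidene)propan-2-one | CC(=O)C=P(c1ccccc1)(c1ccccc1)c1ccccc1 | starting material
3 | (Z)-docos-13-enal | CCCCCCCC/C=C\CCCCCCCCCCCC=O | intermediate
4 | (3E,16Z)-pentacosa-3,16-dien-2-one | CCCCCCCC/C=C\CCCCCCCCCCC/C=C/C(C)=O | intermediate
5 | 1-acetyl-1H-benzotriazole | CC(=O)n1nnc2ccccc12 | starting material
6 | lithium (3E,16Z)-pentacosa-1,3,16-trien-2-olate (cross-conjugated dienolate) | [Li+].CCCCCCCC/C=C\CCCCCCCCCCC/C=C/C(=C)[O-] | intermediate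
7 | lithium (3Z,5E,18Z)-2-oxoheptacosa-3,5,18-trien-4-olate (chelated diketonate) | [Li+].CCCCCCCC/C=C\CCCCCCCCCCC/C=C/C([O-])=C/C(C)=O | intermediate
8 | (5E,18Z)-heptacosa-5,18-diene-2,4-dione (drawn as the diketo tautomer, present mainly as the chelated enol) | CCCCCCCC/C=C\CCCCCCCCCCC/C=C/C(=O)CC(C)=O | intermediate
9 | (2R)-2-[(Z)-henicos-12-en-1-yl]-6-methyl-2H-pyran-4-ol | CCCCCCCC/C=C\CCCCCCCCCCC[C@@H]1C=C(O)C=C(C)O1 | intermediate
10 | (R)-2-[(Z)-henicos-12-en-1-yl]-6-methyl-2,3-dihydro-4H-pyran-4-one | CCCCCCCC/C=C\CCCCCCCCCCC[C@@H]1CC(=O)C=C(C)O1 | target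

**Step count and risks**
Total step count: 3. Longest linear sequence: 3.

**Step 3 (the new step, highest risk).**
- The enantioselectivity or the rate may be too low.
- A racemic background closure may compete, and the ee may erode through the reverse reaction.
- Fallback, using known chemistry: it sets out from aldehyde 3, isolated after the oxidation half of step 1, and comes back at 10.
- Commercial (E)-4-methoxypent-3-en-2-one is converted with LiN(iPr)2 and Me3SiCl (THF, −78 °C) into (E)-4-methoxy-2-(trimethylsilyloxy)penta-1,3-diene F1.
- A catalyst made from Ti(OiPr)4 and (S)-BINOL, with 4 Å molecular sieves in Et2O at −20 °C, adds F1 to 3. (S)-BINOL is the antipode expected to direct attack to the Si face of 3.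
- This catalytic asymmetric Mukaiyama aldol (formal hetero-Diels–Alder) reaction gives (2E,6R,18Z)-2-methoxy-6-(trimethylsilyloxy)heptacosa-2,18-dien-4-one F2.
- CF3CO2H in CH2Cl2 at 0 °C removes the silyl group and closes the ring by addition–elimination with loss of methanol. The carbinol stereocentre is untouched, and the product is 10.

**Step 2.**
- O-acylation, stalling by proton transfer, consumption of 5 by the excess base, or premature racemic ring closure on work-up or on silica are possible.
- Fallback: it sets out from 4 and comes back at 8, replacing acylation by aldol addition and oxidation.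
- Dienolate 6 (from 4 with LiN(iPr)2, THF, −78 °C) is trapped with acetaldehyde to give racemic (5E,18Z)-2-hydroxyheptacosa-5,18-dien-4-one F3.
- The carbinol centre of F3 is erased when Dess–Martin periodinane (1.1 equiv, NaHCO3, CH2Cl2, 0 °C) oxidises it to 8.

**Step 1.**
- The keto ylide may be sluggish in the acidic one-pot medium, the aldehyde may self-condense, or the E:Z ratio may be insufficient.
- Fallback: it sets out from 1 and comes back at 4, replacing olefination by aldol addition and elimination.
- Aldehyde 3 is isolated after the TEMPO/PhI(OAc)2 oxidation.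
- It is treated with commercial 2-(trimethylsilyloxy)propene and BF3·OEt2 (CH2Cl2, −78 °C, aqueous work-up) to give racemic (16Z)-4-hydroxypentacos-16-en-2-one F4.
- F4 is converted with MsCl/Et3N (CH2Cl2, 0 °C) into (16Z)-2-oxopentacos-16-en-4-yl methanesulfonate F5.
- DBU in the same flask eliminates F5 (E1cB) to the E-enone 4.

**Further compounds**
F1 | step 3 | (E)-4-methoxy-2-(trimethylsilyloxy)penta-1,3-diene | CO/C(C)=C/C(=C)O[Si](C)(C)C
F2 | step 3 | (2E,6R,18Z)-2-methoxy-6-(trimethylsilyloxy)heptacosa-2,18-dien-4-one | CCCCCCCC/C=C\CCCCCCCCCCC[C@@H](O[Si](C)(C)C)CC(=O)/C=C(\C)OC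
F3 | step 2 | (5E,18Z)-2-hydroxyheptacosa-5,18-dien-4-one (racemic) | CCCCCCCC/C=C\CCCCCCCCCCC/C=C/C(=O)CC(C)O
F4 | step 1 | (16Z)-4-hydroxypentacos-16-en-2-one (racemic) | CCCCCCCC/C=C\CCCCCCCCCCCC(O)CC(C)=O
F5 | step 1 | (16Z)-2-oxopentacos-16-en-4-yl methanesulfonate (racemic) | CCCCCCCC/C=C\CCCCCCCCCCCC(CC(C)=O)OS(C)(=O)=O
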